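**Retrosynthetic overview**
1. Target 12 ⇐ diester 11 (same carbocycle, both CH2OH groups as methyl esters) by ester reduction.
2. 11 ⇐ achiral, C2-symmetric (E,E)-bis(4-hydroxy-3-methoxybenzylidene)succinate 10 by a proposed chiral-Brønsted-acid-catalysed protio-cyclisation. This one step forms the C1–C8a bond, closes the ring and sets both stereocentres.
3. 10 ⇐ MOM-vanillin 3 (two equivalents) and dimethyl succinate 4 by two sequential Stobbe condensations.
4. Ring order: both benzene rings come from vanillin; the only ring built is the central dihydro ring, closed in step 7.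

Assumption: the sense of induction of the new catalyst cannot be predicted with certainty; the catalyst is defined as the enantiomer that delivers 11, and the first run shows which this is.

**Route**

Step 1
Reactants: 1 vanillin; 2 chloromethyl methyl ether
Product: 3, 3-methoxy-4-(methoxymethoxy)benzaldehyde
Conditions: MOMCl, i-Pr2NEt, CH2Cl2, 0 °C → rt
Reagents that add atoms: chloromethyl methyl ether (2), COCCl
Why: Phenol O-alkylation (MOM protection) keeps the aldehyde electrophilic under the alkoxide conditions of the Stobbe steps, and MOM is later removed by mild acid that leaves the diene diester intact.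

Step 2
Reactants: 3; 4 dimethyl succinate
Product: 5, (E)-3-(methoxycarbonyl)-4-[3-methoxy-4-(methoxymethoxy)phenyl]but-3-enoic acid
Conditions: NaOMe, MeOH, reflux; cold aq. citric acid (pH ≈ 4)
Reagents that add atoms: dimethyl succinate (4), COC(=O)CCC(=O)OC
Why: Stobbe condensation (aldol, γ-lactonisation, E1cB ring opening) gives the half-ester with the favoured E geometry, aryl cis to the CH2CO2H arm; no stereocentre is formed.

Step 3
Reactants: 5; 6 iodomethane
Product: 7, dimethyl (E)-2-[3-methoxy-4-(methoxymethoxy)benzylidene]succinate
Conditions: MeI, KHCO3, DMF, rt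
Reagents that add atoms: iodomethane (6), CI
Why: SN2 O-methylation of the carboxylate under weak base restores a diester without alkene isomerisation and leaves the CH2 free for the second condensation.

Step 4
Reactants: 7; 3 (second equivalent)
Product: 8, (2E,3E)-2,3-bis[3-methoxy-4-(methoxymethoxy)benzylidene]succinic acid monomethyl ester
Conditions: NaOMe, MeOH, reflux; cold aq. citric acid
Reagents that add atoms: aldehyde 3, COCOc1ccc(C=O)cc1OC
Why: A second Stobbe condensation at the remaining α-CH2 gives the E,E-dibenzylidenesuccinate, with both aryl groups cis to the central C–C bond as needed for ring closure.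

Step 5
Reactants: 8; 6 iodomethane
Product: 9, dimethyl (2E,3E)-2,3-bis[3-methoxy-4-(methoxymethoxy)benzylidene]succinate
Conditions: MeI, KHCO3, DMF, rt
Reagents that add atoms: iodomethane (6), CI
Why: SN2 esterification gives the symmetric diester, so it does not matter which carboxyl was free in 8.

Step 6
Reactants: 9
Product: 10, dimethyl (2E,3E)-2,3-bis(4-hydroxy-3-methoxybenzylidene)succinate
Conditions: HCl (1.25 M in MeOH), MeOH/THF, 0 °C → rt
Reagents that add atoms: none
Why: Acid-catalysed acetal cleavage removes the aryl MOM ethers; methyl esters cannot transesterify in MeOH, and this acid is too weak to C-protonate the cinnamate, so no racemic cyclisation occurs.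

Step 7 (key step)
Reactants: 10
Product: 11, dimethyl (1S,2R)-7-hydroxy-1-(4-hydroxy-3-methoxyphenyl)-6-methoxy-1,2-dihydronaphthalene-2,3-dicarboxylate (1-aryl and 2-CO2Me trans)
Conditions: IDPi chiral acid (BINOL-derived imidodiphosphorimidate, 3,3′-Ar = 3,5-(CF3)2C6H3, N-triflyl core; 5 mol%, of the handedness that gives (1S,2R)-11), CHCl3, 4 Å MS, −20 °C → rt; Et3N quench
Reagents that add atoms: none (isomerisation)
Why: Proposed new method: catalytic enantioselective protio-cyclisation of a 2,3-bis(4-hydroxybenzylidene)succinate. The confined strong chiral acid protonates Cα of one feruloyl arm (either arm, since the substrate is C2-symmetric) to give an O-protonated p-quinone methide held by ion pairing and a phenol O–H···anion hydrogen bond. C6 of the second guaiacyl ring (para to its OMe) then attacks the cationic carbon in an intramolecular Friedel–Crafts ring closure, on one face and anti to the C2 ester, and rearomatisation returns the proton to the catalyst. Because protonation is reversible, the C1/C2 pair is selected under Curtin–Hammett control at the C–C bond-forming step, giving trans-(1S,2R). The closest known reactions are the racemic, trans-selective TfOH-mediated cyclisation of 2,3-dibenzylidenesuccinates and chiral-phosphoric-acid-catalysed enantioselective Friedel–Crafts 1,6-additions of arenes to p-quinone methides; the same quinone methide is the intermediate of oxidative 8–8 cyclodimerisation of ferulates, which supports the regiochemistry.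

Step 8
Reactants: 11
Product: 12, (1S,2R)-7-hydroxy-1-(4-hydroxy-3-methoxyphenyl)-2,3-bis(hydroxymethyl)-6-methoxy-1,2-dihydronaphthalene (target, CID 10473569)
Conditions: DIBAL-H (8 equiv), THF, −78 → 0 °C; aq. Rochelle salt
Reagents that add atoms: none
Why: DIBAL-H ester reduction (1,2-hydride delivery) converts both esters to primary alcohols without reducing the styrenyl C3=C4 bond or disturbing C1 or C2; two equivalents are consumed by the phenols.

**Compound list**
1 | vanillin (4-hydroxy-3-methoxybenzaldehyde) | COc1cc(C=O)ccc1O | starting material
2 | chloromethyl methyl ether | COCCl | starting material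
3 | 3-methoxy-4-(methoxymethoxy)benzaldehyde | COCOc1ccc(C=O)cc1OC | intermediate
4 | dimethyl succinate | COC(=O)CCC(=O)OC | starting material
5 | (E)-3-(methoxycarbonyl)-4-[3-methoxy-4-(methoxymethoxy)phenyl]but-3-enoic acid | COC(=O)/C(CC(=O)O)=C/c1ccc(OCOC)c(OC)c1 | intermediate
6 | iodomethane | CI | starting material
7 | dimethyl (E)-2-[3-methoxy-4-(methoxymethoxy)benzylidene]succinate | COC(=O)/C(CC(=O)OC)=C/c1ccc(OCOC)c(OC)c1 | intermediate
8 | (2E,3E)-2,3-bis[3-methoxy-4-(methoxymethoxy)benzylidene]succinic acid monomethyl ester | COC(=O)/C(=C/c1ccc(OCOC)c(OC)c1)C(\C(=O)O)=C/c1ccc(OCOC)c(OC)c1 | intermediate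
9 | dimethyl (2E,3E)-2,3-bis[3-methoxy-4-(methoxymethoxy)benzylidene]succinate | COC(=O)/C(=C/c1ccc(OCOC)c(OC)c1)C(\C(=O)OC)=C/c1ccc(OCOC)c(OC)c1 | intermediate
10 | dimethyl (2E,3E)-2,3-bis(4-hydroxy-3-methoxybenzylidene)succinate | COC(=O)/C(=C/c1ccc(O)c(OC)c1)C(\C(=O)OC)=C/c1ccc(O)c(OC)c1 | intermediate
11 | dimethyl (1S,2R)-7-hydroxy-1-(4-hydroxy-3-methoxyphenyl)-6-methoxy-1,2-dihydronaphthalene-2,3-dicarboxylate | COc1cc([C@H]2c3cc(O)c(OC)cc3C=C(C(=O)OC)[C@@H]2C(=O)OC)ccc1O | intermediate
12 | (1S,2R)-7-hydroxy-1-(4-hydroxy-3-methoxyphenyl)-2,3-bis(hydroxymethyl)-6-methoxy-1,2-dihydronaphthalene | COc1cc([C@H]2c3cc(O)c(OC)cc3C=C(CO)[C@@H]2CO)ccc1O | target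

**Totals**
Total steps: 8. Longest linear sequence: 8 (fully linear from vanillin; aldehyde 3 is used twice).

**Three steps most likely to fail**
1. Step 7 (proposed new asymmetric protio-cyclisation). The acid may be too weak to C-protonate the cinnamate, or the ee may be low. Fallback (known chemistry): give up catalytic control. Carry acid-stable isopropyl ethers instead of MOM, cyclise the E,E-diester with stoichiometric TfOH in CH2Cl2 (the established racemic, trans-selective reaction), cleave the isopropyl ethers with BCl3, and resolve rac-11 by preparative chiral SFC or via diastereomeric bis-camphanate esters of the phenols. Then reduce as in step 8.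
2. Step 4 (second Stobbe). Electron-rich aldehydes can give low yields and E/Z mixtures. Fallback: form the central C2–C3 bond by coupling instead of condensation. Convert 3 to methyl (Z)-2-bromo-3-arylacrylate by Wittig reaction with Ph3P=C(Br)CO2Me, then carry out Ni(0)-mediated reductive homocoupling (NiCl2(PPh3)2/Zn) with retention of alkene geometry to give 9 directly.
3. Step 8 (reduction with free phenols). Aluminium phenoxide aggregation may stall the reduction, and the transient C2 aldehyde could epimerise. Fallback: change the protecting-group strategy. Bis-silylate 11 (TBSCl, imidazole), reduce the non-acidic diester with DIBAL-H at −78 °C, then desilylate with TBAF/AcOH.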